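**Retrosynthetic overview**

- The strategy rests on the two aryl–CH2 bonds at the ends of the (CH2)14 bridge. Chain C1 sits on C5 of ring A, meta to both ring A oxygens. Chain C14 sits on C6 of ring B, meta to both hydroxyls and ortho to the bridging ether oxygen. Electrophilic alkylation cannot reach either carbon, but each can carry a bromide, and the fourteen methylenes correspond to tetradeca-1,13-diene.
- Target ⇐ tri-O-methyl macrocycle (one BBr3 demethylation) ⇐ dibromo diaryl ether + 1,14-bis(9-BBN)tetradecane, by a two-fold B-alkyl Suzuki–Miyaura coupling that forms C5(ring A)–C1 and C6(ring B)–C14 and closes the 20-membered ring.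
- Dibromo diaryl ether ⇐ 2-bromo-4,6-dimethoxyphenol + (3-bromo-5-methoxyphenyl)boronic acid (Chan–Lam); the phenol ⇐ 1-bromo-3,5-dimethoxybenzene (Vilsmeier formylation, then Baeyer–Villiger/Dakin oxidation).
- All three phenols are carried as methyl ethers; both benzene rings are bought, the diaryl ether is made first, and the macrocycle is the only ring formed.

Key step: step 5

Remark: the target has no stereocentre, and (3-bromo-5-methoxyphenyl)boronic acid is taken as a purchasable building block.

**Route**

Step 1
Reactants: 1 1-bromo-3,5-dimethoxybenzene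
Product: 3 2-bromo-4,6-dimethoxybenzaldehyde, via aryl iminium salt 2 (not isolated)
Conditions: POCl3 (3 equiv), DMF, 0 °C then 90 °C; then ice/H2O
Reagents that add atoms: N,N-dimethylformamide CN(C)C=O; water O
Why: Vilsmeier–Haack formylation, in which the chloroiminium electrophile should attack C2 of 1 (para to one methoxy, ortho to the other) rather than the more crowded C4 between the two methoxy groups, and hydrolysis of iminium salt 2 releases the aldehyde.

Step 2
Reactants: 3 2-bromo-4,6-dimethoxybenzaldehyde
Product: 5 2-bromo-4,6-dimethoxyphenol, via aryl formate 4 (not isolated)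
Conditions: mCPBA (1.3 equiv), CH2Cl2, 0 °C to rt; aq. NaHCO3 wash; then K2CO3 (cat.), MeOH, rt
Reagents that add atoms: 3-chloroperoxybenzoic acid (mCPBA) OOC(=O)c1cccc(Cl)c1
Why: Baeyer–Villiger oxidation with a Dakin-type outcome, in which the electron-rich aryl group (ortho and para methoxy) should migrate in preference to hydride to give formate 4, which mild methanolysis cleaves to the phenol without touching the aryl bromide or the methyl ethers.

Step 3
Reactants: 5 2-bromo-4,6-dimethoxyphenol; 6 (3-bromo-5-methoxyphenyl)boronic acid (2 equiv)
Product: 7 1-bromo-2-(3-bromo-5-methoxyphenoxy)-3,5-dimethoxybenzene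
Conditions: Cu(OAc)2 (1 equiv), pyridine (5 equiv), 4 Å MS, CH2Cl2, O2 (1 atm), rt
Reagents that add atoms: none
Why: Chan–Lam O-arylation, in which the aryl group passes from boron to divalent copper, oxidation gives a trivalent copper aryl phenoxide and C–O reductive elimination follows at room temperature with dioxygen as terminal oxidant, conditions that leave both aryl bromides alone and are known to accept 2,6-disubstituted phenols.

Step 4
Reactants: 8 tetradeca-1,13-diene
Product: 9 1,14-bis(9-borabicyclo[3.3.1]nonan-9-yl)tetradecane (used as its THF solution)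
Conditions: 9-BBN-H dimer (2.05 equiv of B–H), THF, 0 °C to rt, argon
Reagents that add atoms: 9-borabicyclo[3.3.1]nonane B1C2CCCC1CCC2
Why: Hydroboration, in which 9-BBN-H adds anti-Markovnikov to both terminal alkenes with very high selectivity for the terminal carbon, giving primary B-alkyl-9-BBN groups that transfer well in sp3–sp2 Suzuki coupling.

Step 5
Reactants: 7 1-bromo-2-(3-bromo-5-methoxyphenoxy)-3,5-dimethoxybenzene; 9 1,14-bis(9-borabicyclo[3.3.1]nonan-9-yl)tetradecane (1.1 equiv)
Product: 11 tri-O-methyl ether of the 20-membered macrocycle, via mono-coupled seco borane 10 (not isolated)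
Conditions: Pd(dppf)Cl2·CH2Cl2 (10 mol %, two portions), Cs2CO3 (6 equiv), DMF/THF/H2O, 70 °C, degassed; THF solution of 7 and 9 added by syringe pump over 12 h, final concentration about 2 mM
Reagents that add atoms: none
Why: This is a B-alkyl Suzuki–Miyaura coupling run twice in one flask: zerovalent palladium formed from Pd(dppf)Cl2 inserts into an aryl C–Br bond, the base-activated primary alkyl-9-BBN borate passes its CH2 group to divalent palladium, and reductive elimination, fast with the wide-bite-angle dppf ligand, should outrun β-hydride elimination. The closest known reaction type is the B-alkyl Suzuki macrocyclisation of an aryl halide carrying an ω-borylalkyl chain, here preceded in the same flask by an intermolecular coupling. The first coupling should join chain C1 to C5 of ring A at the unhindered bromide to give seco borane 10, and the 20-membered ring is then closed by intramolecular sp2–sp3 coupling between C6 of ring B and chain C14, an end-to-end macrocyclisation of a flexible saturated tether. No stereocentre is formed. The step needs ring closure to beat chain growth and the two bromides to react in sequence: slow co-addition keeps 7 and 9 at a low stationary concentration, and the ring B bromide, flanked by the aryloxy group, should add to palladium more slowly and so be left for the intramolecular event; because the diborane is symmetric, either order of coupling leads to the same macrocycle.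

Step 6
Reactants: 11 tri-O-methyl ether of the 20-membered macrocycle
Product: 12 CNP0173380.0 (the triphenol target)
Conditions: BBr3 (8 equiv), CH2Cl2, −78 °C to rt; then H2O, 0 °C
Reagents that add atoms: none
Why: Lewis-acid ether cleavage, in which BBr3 binds each methoxy oxygen and bromide attacks the methyl carbon (SN2), removing all three methyl groups while the diaryl ether, which has no sp3 C–O bond, and the saturated bridge stay intact.

**Compound list**

1 | 1-bromo-3,5-dimethoxybenzene | COc1cc(OC)cc(Br)c1 | starting material
2 | [(2-bromo-4,6-dimethoxyphenyl)methylidene]dimethyliminium dichlorophosphate (aryl iminium salt) | C[N+](C)=Cc1c(Br)cc(OC)cc1OC.[O-]P(=O)(Cl)Cl | intermediate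
3 | 2-bromo-4,6-dimethoxybenzaldehyde | O=Cc1c(Br)cc(OC)cc1OC | intermediate
4 | 2-bromo-4,6-dimethoxyphenyl formate (aryl formate) | O=COc1c(Br)cc(OC)cc1OC | intermediate
5 | 2-bromo-4,6-dimethoxyphenol | Oc1c(Br)cc(OC)cc1OC | intermediate
6 | (3-bromo-5-methoxyphenyl)boronic acid | COc1cc(Br)cc(B(O)O)c1 | starting material
7 | 1-bromo-2-(3-bromo-5-methoxyphenoxy)-3,5-dimethoxybenzene | COc1cc(Br)cc(Oc2c(OC)cc(OC)cc2Br)c1 | intermediate
8 | tetradeca-1,13-diene | C=CCCCCCCCCCCCC=C | starting material
9 | 1,14-bis(9-borabicyclo[3.3.1]nonan-9-yl)tetradecane | B1(CCCCCCCCCCCCCCB2C3CCCC2CCC3)C2CCCC1CCC2 | intermediate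
10 | 9-{14-[3-(2-bromo-4,6-dimethoxyphenoxy)-5-methoxyphenyl]tetradecyl}-9-borabicyclo[3.3.1]nonane (mono-coupled seco borane) | COc1cc(CCCCCCCCCCCCCCB2C3CCCC2CCC3)cc(Oc2c(OC)cc(OC)cc2Br)c1 | intermediate
11 | tri-O-methyl ether of the 20-membered macrocycle (ring A OMe at C1, ring B OMe at C2 and C4, (CH2)14 bridge from C5 of ring A to C6 of ring B) | COc1cc2cc(c1)Oc1c(OC)cc(OC)cc1CCCCCCCCCCCCCC2 | intermediate
12 | CNP0173380.0 (triphenol macrocycle) | Oc1cc2cc(c1)Oc1c(O)cc(O)cc1CCCCCCCCCCCCCC2 | target

**Totals**

Total step count: 6. Longest linear sequence: 5 steps (steps 1, 2, 3, 5, 6 from compound 1); step 4 is a one-step side branch.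

**Steps most likely to fail**

1. Step 5. Chain growth may outpace ring closure, and the borane terminus of 10 may be lost by protodeboronation before the slower ring B bromide has reacted.
   - Fallback: it sets out from 7 and returns at 11. Exhaustive two-fold B-alkyl Suzuki coupling at ordinary concentration with 9-(oct-7-en-1-yl)-9-borabicyclo[3.3.1]nonane F1 should give 1-(oct-7-en-1-yl)-2-[3-methoxy-5-(oct-7-en-1-yl)phenoxy]-3,5-dimethoxybenzene F2. F1 is made in THF from octa-1,7-diene in fivefold excess and 9-BBN-H, and the coupling uses Pd(dppf)Cl2, Cs2CO3, DMF/THF/H2O, 70 °C.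
   - Ring-closing metathesis with the second-generation Grubbs catalyst (CH2Cl2, 40 °C, 1 mM) should then close the 20-membered ring as the macrocyclic alkene F3, an E/Z mixture. Hydrogenation (H2, Pd/C, EtOAc) should saturate the bridge to give 11, and step 6 follows unchanged.
   - The aryl–CH2 bonds are still made by B-alkyl Suzuki coupling, but the ring is closed by alkene metathesis instead.

2. Step 3. C–O bond formation at the doubly ortho-substituted phenol may be slow, so that protodeboronation and homocoupling use up the boronic acid.
   - Fallback: it sets out from 5 and returns at 7. Commercial 1-bromo-3-iodo-5-methoxybenzene is oxidised with mCPBA and TsOH·H2O in MeCN and trapped with 1,3,5-trimethoxybenzene to give (3-bromo-5-methoxyphenyl)(2,4,6-trimethoxyphenyl)iodonium 4-methylbenzenesulfonate F4.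
   - Metal-free O-arylation of 5 with F4 (K2CO3, toluene, 55 °C) should transfer the bromo-methoxyphenyl group, the trimethoxyphenyl group acting as the non-transferred ligand, and give 7. No metal that could touch the aryl bromides is present.

3. Step 2. Excess peracid may over-oxidise the electron-rich phenol, and hydride migration to the benzoic acid may compete at the doubly ortho-substituted aldehyde.
   - Fallback: it sets out from 1 and returns at 5, bypassing steps 1 and 2. Iodination of 1 (N-iodosuccinimide, cat. CF3CO2H, MeCN, rt) should give 1-bromo-2-iodo-3,5-dimethoxybenzene F5.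
   - Selective iodine–magnesium exchange (iPrMgCl·LiCl, THF, −40 °C) should give (2-bromo-4,6-dimethoxyphenyl)magnesium chloride F6, which is trapped with B(OMe)3 as dimethyl (2-bromo-4,6-dimethoxyphenyl)boronate F7.
   - Oxidation in the same flask (H2O2, aq. NaOH, 0 °C, then acidification) should give 5. The hydroxyl is thus introduced by boron-to-oxygen migration rather than by oxidation of an aldehyde.

**Further compounds**

F1 | step 5 | 9-(oct-7-en-1-yl)-9-borabicyclo[3.3.1]nonane | C=CCCCCCCB1C2CCCC1CCC2
F2 | step 5 | 1-(oct-7-en-1-yl)-2-[3-methoxy-5-(oct-7-en-1-yl)phenoxy]-3,5-dimethoxybenzene | COc1cc(CCCCCCC=C)cc(Oc2c(OC)cc(OC)cc2CCCCCCC=C)c1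
F3 | step 5 | macrocyclic alkene, tri-O-methyl ether with a C7=C8 double bond in the bridge (E/Z mixture) | COc1cc2cc(c1)Oc1c(OC)cc(OC)cc1CCCCCCC=CCCCCCC2
F4 | step 3 | (3-bromo-5-methoxyphenyl)(2,4,6-trimethoxyphenyl)iodonium 4-methylbenzenesulfonate | COc1cc(Br)cc([I+]c2c(OC)cc(OC)cc2OC)c1.Cc1ccc(cc1)S(=O)(=O)[O-]
F5 | step 2 | 1-bromo-2-iodo-3,5-dimethoxybenzene | COc1cc(OC)c(I)c(Br)c1
F6 | step 2 | (2-bromo-4,6-dimethoxyphenyl)magnesium chloride | COc1cc(OC)c([Mg]Cl)c(Br)c1
F7 | step 2 | dimethyl (2-bromo-4,6-dimethoxyphenyl)boronate | COB(OC)c1c(Br)cc(OC)cc1OC
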